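Locants used throughout: decalin carbons C1–C10 (ring A = C1, C2, C3, C4, C5, C10; ring B = C5, C6, C7, C8, C9, C10); C11 = carbinol carbon of the branch on C7; Cα = benzylic carbon; C1′–C6′ = arene carbons, C1′ bonded to Cα. β is the face of the decalin that carries the C10 methyl group, α the opposite face.

Remark on the chemistry: the C11 hydroxyl is carried as a triethylsilyl ether, not a trimethylsilyl ether. It should survive chromatography, two ylide steps and the Lewis acid of the cycloaddition, and it falls in the fluoride step that the endgame needs anyway.

## Analysis of the target

The target (23) joins a fully substituted arene, 2,4,6-trihydroxy-3,5-diformylphenyl (C1′–C6′), through the benzylic methine Cα, which also bears an isobutyl group, to C1 of a trans-fused decalin of the eudesmane type. Ring A (C1, C2, C3, C4, C5, C10) and ring B (C5, C6, C7, C8, C9, C10) share the C5–C10 bond; C10 is quaternary with the angular methyl, C4 is a tertiary methyl carbinol and C7 carries a 2-hydroxypropan-2-yl group (C11). There are six stereocentres: C10 (methyl β) and C5 (H α) define the trans fusion; the Cα branch on C1 is β, equatorial and cis to the angular methyl; the C4 hydroxyl is α and equatorial, so the C4 methyl is axial and syn to the C10 methyl; the C7 branch is β and equatorial; Cα is S. Five of them (Cα, C1, C10, C5, C4) form one contiguous array, whereas C7 stands alone on ring B. The sensitive parts are the phloroglucinol dialdehyde (acidic, chelating, easily oxidised, electrophilic at both formyl groups) and the two tertiary alcohols, which dehydrate under strong acid. The hard points are the quaternary C10 between two stereocentres, the crowded Cα between C1/C10 and a 2,6-dioxygenated arene, and the C4 carbinol with its axial methyl. The plan rests on one feature: with a C3=C4 double bond, ring A is a cyclohexene made of a C2=C3–C4=C5 diene and a C1=C10 dienophile, the two are linked by the ring B carbons C6–C9, and C1 carries the one-carbon branch (the future Cα) that can activate the dienophile as a formyl group.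

## Retrosynthetic reasoning

23 from 22. The last change is the saturation of a C=C bond in the four-carbon branch on Cα, which leads back to the methallyl compound 22. The reason is polarity: an isobutyl group can reach the electrophilic Cα only as a nucleophile, and the four-carbon nucleophiles that tolerate free formyl groups and acidic phenols are π-nucleophiles such as the allylsilane 19, which leave an alkene behind. The forward step has to hydrogenate an unhindered 1,1-disubstituted alkene without reducing two aryl aldehydes; no stereocentre is involved.

22 from 21. The C2′ phenol and the terminal C=C bond of the methallyl group are reconnected to the pyran ring of chroman 21, whose tertiary ring carbon carries a CH2SiMe3 group. This C–O bond is the one a cycloaddition of 19 forms naturally. Its cleavage is a fluoride-triggered 1,2-elimination, and the same fluoride removes the silyl ether on the C11 oxygen, so ring opening and deprotection cost one step.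

21 from 17, 18 and 19. The bonds C1′–Cα and Cα–CH2 (with the pyran C–O bond) are cut in one operation, giving the decalin aldehyde 17, the complete arene 18 and the four-carbon unit 19. Cutting here, and not inside the arene, means the hexasubstituted benzene never has to be built or formylated, and the aldehyde carbon of 17 becomes Cα. Forward, condensation of 17 with the single free ring carbon of 18 must give the o-quinone methide 20, and 19 must add to its exocyclic carbon from the face that the C1 stereocentre leaves open.

17 from 13 by way of 16 and 14. The C4–O bond is disconnected to the C3=C4 alkene of 13. The carbinol needs oxygen on the α face and a hydrogen on C3; epoxidation anti to the axial C10 methyl (14) and hydride delivery to the less substituted epoxide carbon (16) give exactly that. Addition of a methyl nucleophile to a C4 ketone was not chosen, because equatorial attack would place the methyl on the α face. The price is that the hydride also reduces the formyl group, so 16 must be reoxidised to 17.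

13 from 12. With the C3=C4 bond in place, cutting C5–C10 and C1–C2 opens both rings at once to the acyclic trienal 12. No other pair of bonds removes two rings, the quaternary carbon and three stereocentres together while leaving a carbonyl carbon on C1 and the alkene where the C4 carbinol needs it. The forward reaction must bring a β,β-disubstituted enal onto a tethered diene in the endo mode, through a chair-like tether whose only stereocentre, C7, decides the face.

12 from 8 and 9 by way of 10 and 11. The C1=C10 bond is cut to the methyl ketone 8 and the two-carbon phosphonate 9; the ketone methyl is the future angular methyl. Olefination gives enoate 10, and oxidation-state adjustment through allylic alcohol 11 gives the enal. The sequence must deliver the E isomer, because that geometry becomes the cis relation of formyl group and angular methyl.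

8 from 6 and 7, and 6 from 4 and 5. The diene is cut at C2=C3 (methylene from 7) and at C4=C5 (three-carbon unit from the stabilised ylide 5). Both olefinations must occur at an aldehyde in the presence of the methyl ketone, which their relative reactivity allows. The stabilised ylide sets the E geometry that puts the tether on the outside of the diene.

4 from 1 by way of 2. Reconnecting the two carbonyl carbons of 4 (future C5 and C10) gives the cyclohexene of the terpene 1. The ring of 1 is a device: its cleavage releases an aldehyde and a methyl ketone that are already differentiated, correctly spaced, and flank the stereocentre that becomes C7 with its oxygenated branch. Silylation (2) comes first, so the tertiary hydroxyl neither closes onto the aldehyde nor meets the Lewis acid later.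

## Alternatives that were turned down

Alternative 1: Robinson annulation of ring B onto a loaded ring A.
- Disconnection: C9–C10 and C5=C6; ring B is removed from octalone A3, leaving the fully substituted cyclohexanone A1 and methyl vinyl ketone A2.
- Forward key step: the enolate of A1, which can form only towards C10 because C4 is quaternary, adds to A2, and the side-chain methyl ketone condenses onto the C5 carbonyl.
- For it: this is textbook enolate chemistry. The quaternary C10 arises from a Michael addition that should occur anti to the large C1 substituent, which is the correct relative configuration. The arene and Cα are already attached, so no hindered late coupling is needed. On the creation of C10 it is stronger than the chosen route, whose cycloaddition forces a fully substituted dienophile carbon into a pericyclic transition state.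
- Against it: the step builds one ring and one stereocentre, and much is left afterwards. The C7 carbonyl of A3 must become CH–C(CH3)2OH. The C5=C6 bond must be reduced to the trans fusion while the C4 oxygen sits γ to the enone, where dissolving-metal reduction would expel it and catalytic hydrogenation gives no reliable trans selectivity. Two formyl groups must still be introduced and three aryl methyl ethers cleaved next to two tertiary alcohols. A1 itself, with Cα, C1, C4 and the hindered aryl group, needs a synthesis that this plan does not supply, and no chiral-pool element fixes the absolute configuration.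
- Comparison: the chosen strategy gives up the safe enolate step but gains both rings, C10 and three stereocentres in one reaction, the C7 branch from the start, and an alkene placed for the C4 carbinol.

Alternative 2: three-component quinone methide assembly at Cα as the strategic step.
- Disconnection: C1′–Cα and Cα–CH2 in a single operation, with no ring formed.
- Forward key step: the free hydroxy aldehyde A4 condenses with 18 to an o-quinone methide, and 19 attacks its exocyclic carbon directly to give the open-chain methallyl compound A5 (the same structure as 22).
- For it: maximal convergence; the whole arene comes from a purchased compound; the endgame is the shortest conceivable (A5 is one hydrogenation from 23); and the allylic-strain model predicts the correct Cα configuration. On these points it is at least as strong as the chosen strategy, which uses the same pair of bonds as a late tactic.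
- Against it: as a strategy it addresses only the last carbon. It presupposes A4, whose trans-decalin with quaternary C10 and four stereocentres is the real problem and needs its own ring-forming plan. The direct open-chain capture competes with collapse of the zwitterion to a chroman. All the risk falls on the most advanced intermediate.
- Comparison: the chosen strategy supplies what is missing here, a short origin for the decalin aldehyde. It runs the coupling in the better precedented cycloaddition mode with a separate ring opening (steps 12 and 13), at the cost of one extra operation that is merged with the deprotection.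

Alternative 3: silicon-tethered triyne cyclotrimerisation to write the arene.
- Disconnection: the arene bonds C2′–C3′, C4′–C5′ and C6′–C1′; arene A7 is opened to the linear triyne A6, in which two diisopropylsilylene tethers link ynol oxygens to propargylic oxymethyl groups.
- Forward key step: a rhodium catalyst cyclotrimerises A6, closing the benzene ring and two temporary dioxasiline rings.
- For it: the substitution pattern of the hexasubstituted benzene is encoded without ambiguity; no electrophilic aromatic chemistry and no condensation at a hindered aldehyde is needed. On regiochemical certainty of the arene it is stronger than any route that functionalises a benzene ring.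
- Against it: A6 contains three silyl ynol ethers, a labile function prone to isomerisation to silylketenes and to hydrolysis. Its propargylic Cα stereocentre next to C1 must be made and controlled by another hindered addition. After the cyclisation five Si–O bonds must be cleaved and two benzylic alcohols oxidised to aldehydes on an oxidation-prone phloroglucinol. The decalin is not addressed at all.
- Comparison: the regiochemical advantage is worth little here, because the chosen route buys the finished arene as 18 and attaches it in one step. The chosen strategy spends its key step on the part that cannot be bought, the decalin, and is shorter by many steps.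

Key step: step 8

## Route

Step 1
Reactants: 1 (R)-α-terpineol
Product: 2 (R)-α-terpineol triethylsilyl ether
Conditions: TESOTf, 2,6-lutidine, CH2Cl2, 0 °C
Reagents that add atoms: triethylsilyl trifluoromethanesulfonate, CC[Si](CC)(CC)OS(=O)(=O)C(F)(F)F
Why: Silylation of a hindered tertiary alcohol with a silyl triflate and a non-nucleophilic base is standard protection; the ether prevents lactol formation after ring cleavage and keeps the hydroxyl away from the Lewis acid of step 8, and the stereocentre is untouched.

Step 2
Reactants: 2 (R)-α-terpineol triethylsilyl ether
Product: 4 (3R)-6-oxo-3-[2-(triethylsilyloxy)propan-2-yl]heptanal, via secondary ozonide 3 (not isolated)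
Conditions: O3, CH2Cl2, −78 °C; then PPh3, −78 °C to rt
Reagents that add atoms: ozone, [O-][O+]=O
Why: Ozonolysis with reductive work-up (Criegee mechanism) cleaves the only C=C bond and should deliver the aldehyde (future C5) and the methyl ketone (future C10 with its methyl) already differentiated; the stereocentre (future C7) is not involved.

Step 3
Reactants: 4 (3R)-6-oxo-3-[2-(triethylsilyloxy)propan-2-yl]heptanal, 5 2-(triphenylphosphoranylidene)propanal
Product: 6 (2E,5R)-2-methyl-8-oxo-5-[2-(triethylsilyloxy)propan-2-yl]non-2-enal
Conditions: toluene, 90 °C
Reagents that add atoms: 5 2-(triphenylphosphoranylidene)propanal, CC(C=O)=P(c1ccccc1)(c1ccccc1)c1ccccc1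
Why: Wittig olefination with a formyl-stabilised ylide should react with the aldehyde and not with the methyl ketone and should give the E-configured 2-methyl enal, which fixes the C4=C5 geometry and the C4 methyl.

Step 4
Reactants: 6 (2E,5R)-2-methyl-8-oxo-5-[2-(triethylsilyloxy)propan-2-yl]non-2-enal, 7 methyltriphenylphosphonium bromide
Product: 8 (5R,7E)-8-methyl-5-[2-(triethylsilyloxy)propan-2-yl]deca-7,9-dien-2-one
Conditions: 7, NaN(SiMe3)2, THF, 0 °C; then 6 (ylide 1.05 equiv), −78 °C to −20 °C
Reagents that add atoms: 7 methyltriphenylphosphonium bromide, C[P+](c1ccccc1)(c1ccccc1)c1ccccc1.[Br-]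
Why: Wittig methylenation; at low temperature and with about one equivalent the non-stabilised ylide should add to the enal carbonyl much faster than to the saturated methyl ketone, giving the 2-methyl-1,3-diene with the C4=C5 geometry unchanged.

Step 5
Reactants: 8 (5R,7E)-8-methyl-5-[2-(triethylsilyloxy)propan-2-yl]deca-7,9-dien-2-one, 9 triethyl phosphonoacetate
Product: 10 ethyl (2E,6R,8E)-3,9-dimethyl-6-[2-(triethylsilyloxy)propan-2-yl]undeca-2,8,10-trienoate
Conditions: 9, NaH, THF, 0 °C; then 8, rt to 50 °C
Reagents that add atoms: 9 triethyl phosphonoacetate, CCOC(=O)CP(=O)(OCC)OCC
Why: Horner–Wadsworth–Emmons olefination of the methyl ketone should favour the E enoate (ester trans to the longer chain); the minor geometric isomer is to be removed by chromatography here or after step 6, and diene and silyl ether are stable to the base.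

Step 6
Reactants: 10 ethyl (2E,6R,8E)-3,9-dimethyl-6-[2-(triethylsilyloxy)propan-2-yl]undeca-2,8,10-trienoate
Product: 11 (2E,6R,8E)-3,9-dimethyl-6-[2-(triethylsilyloxy)propan-2-yl]undeca-2,8,10-trien-1-ol
Conditions: i-Bu2AlH (2.5 equiv), CH2Cl2, −78 °C
Reagents that add atoms: none
Why: 1,2-Reduction of the enoate by the aluminium hydride at low temperature should give the allylic alcohol without touching the diene or the C=C geometry.

Step 7
Reactants: 11 (2E,6R,8E)-3,9-dimethyl-6-[2-(triethylsilyloxy)propan-2-yl]undeca-2,8,10-trien-1-ol
Product: 12 (2E,6R,8E)-3,9-dimethyl-6-[2-(triethylsilyloxy)propan-2-yl]undeca-2,8,10-trienal (E,E-trienal)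
Conditions: activated MnO2 (excess), CH2Cl2, rt
Reagents that add atoms: none
Why: Allylic oxidation on MnO2 is selective for the allylic alcohol and should not isomerise the trisubstituted C=C bond, so the E enal needed for the cycloaddition is obtained.

Step 8
Reactants: 12 (2E,6R,8E)-3,9-dimethyl-6-[2-(triethylsilyloxy)propan-2-yl]undeca-2,8,10-trienal
Product: 13 trans-octalin C1-carbaldehyde (C3=C4; formyl on C1 β; H on C5 α; silyloxypropyl on C7 β; methyl on C10 β)
Conditions: Me2AlCl (1.2 equiv), CH2Cl2, −78 °C to 0 °C
Reagents that add atoms: none
Why: Me2AlCl binds the formyl oxygen of 12 and lowers the LUMO of the E enal, so that a concerted but asynchronous (4+2) cycloaddition with the tethered 2-methyl diene should occur below room temperature, the C5–C10 bond being more advanced than C1–C2 and the developing positive charge resting on the methyl-bearing C4. The closest known reaction type is the Lewis-acid-promoted intramolecular Diels–Alder reaction of terminally activated 1,7,9-decatrienes to trans-fused octalins; a β,β-disubstituted enal that must create a quaternary carbon lies at the slow end of that class. Ring A closes as the new cyclohexene by suprafacial addition on diene and dienophile, and ring B closes in the same event as a six-membered carbocycle through the four-carbon tether C6–C9, which adopts a chair-like arrangement in the transition state. C1 and C10 are set together by the retained E geometry of the enal, which places the formyl group cis to the angular methyl. C5 is set relative to C10 by the endo orientation of the aluminium-bound formyl group, which puts the tether exo and leads to the trans ring fusion. The absolute sense of all three new centres is relayed from C7, because the bulky silyloxypropyl group occupies an equatorial position on the chair-like tether and so selects one face of the diene. The step needs endo over exo selectivity, diene-face selectivity and chemoselectivity for cycloaddition over cationic reactions of the diene; Lewis-acid complexation strengthens the endo preference, the size of the C7 substituent secures the face, the tether fixes the regiochemistry, and low temperature with a proton-scavenging alkylaluminium chloride protects the diene and the silyl ether.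

Step 9
Reactants: 13 trans-octalin C1-carbaldehyde
Product: 14 3α,4α-epoxy decalin C1-carbaldehyde
Conditions: mCPBA (1.05 equiv), NaHCO3, CH2Cl2, 0 °C
Reagents that add atoms: 3-chloroperoxybenzoic acid, OOC(=O)c1cccc(Cl)c1
Why: Prilezhaev epoxidation; the electron-rich trisubstituted C3=C4 bond is the only alkene and should be attacked from the α face, because the axial C10 methyl shields the β face, while buffering, one equivalent of peracid and 0 °C hold back Baeyer–Villiger oxidation of the hindered aldehyde and loss of the silyl ether.

Step 10
Reactants: 14 3α,4α-epoxy decalin C1-carbaldehyde
Product: 16 decalin diol (1β-hydroxymethyl; 4α-hydroxy-4β-methyl), via epoxy alcohol 15 (not isolated)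
Conditions: LiAlH4 (4 equiv), THF, 0 °C, then reflux
Reagents that add atoms: none
Why: The hydride reduces the aldehyde at once and then opens the trisubstituted epoxide by SN2 attack at the secondary C3 from the β face, which leaves the oxygen on C4 on the α face (equatorial hydroxyl, axial methyl). Attack at the tertiary C4, which the diaxial-opening (Fürst–Plattner) rule would favour, is blocked by substitution and by the syn-axial C10 methyl, so heating is planned for the slower diequatorial mode.

Step 11
Reactants: 16 decalin diol
Product: 17 4α-hydroxy decalin C1β-carbaldehyde
Conditions: Dess–Martin periodinane, NaHCO3, CH2Cl2, 0 °C to rt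
Reagents that add atoms: none
Why: Dess–Martin oxidation converts the primary alcohol to the aldehyde; the tertiary alcohol cannot be oxidised, the trans-diequatorial 1,4-relation of formyl and hydroxyl excludes lactol formation, and C1 already has its more stable equatorial configuration.

Step 12
Reactants: 17 4α-hydroxy decalin C1β-carbaldehyde, 18 2,4,6-trihydroxyisophthalaldehyde, 19 methallyltrimethylsilane
Product: 21 5,7-dihydroxy-2-methyl-2-(trimethylsilylmethyl)chroman-6,8-dicarbaldehyde carrying the decalin on C4 (Cα), via o-quinone methide 20 (not isolated)
Conditions: ethylenediammonium diacetate (20 mol%), 19 (10 equiv), 1,4-dioxane, 80 °C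
Reagents that add atoms: 18 2,4,6-trihydroxyisophthalaldehyde, O=Cc1c(O)cc(O)c(C=O)c1O; 19 methallyltrimethylsilane, C=C(C)C[Si](C)(C)C
Why: Domino Knoevenagel condensation and inverse-electron-demand oxa-Diels–Alder reaction: the only free ring carbon of 18 condenses with 17 to the o-quinone methide 20, whose oxadiene is captured by the electron-rich 1,1-disubstituted alkene of 19, with oxygen bonding to the tertiary, silicon-stabilised carbon. Cα is set by allylic 1,3-strain: the C1–H bond eclipses the exocyclic C=C bond and the alkene approaches anti to the quaternary C10, which corresponds to the Cα configuration of 23; the new chroman C2 centre is of no consequence because it disappears in step 13.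

Step 13
Reactants: 21 silylmethyl chroman
Product: 22 methallyl analogue of the target
Conditions: n-Bu4NF (6 equiv), THF, rt to 50 °C; aq. NH4Cl
Reagents that add atoms: none
Why: Fluoride attacks the trimethylsilyl group and the β-aryloxy group leaves as a vinylogous carboxylate, the same Peterson-type 1,2-elimination by which 2-(trimethylsilyl)ethyl ethers are cleaved; this opens the pyran ring to the free C2′ phenol and the methallyl group. The same reagent removes the triethylsilyl ether, and no stereocentre of 22 is touched.

Step 14
Reactants: 22 methallyl analogue of the target
Product: 23 target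
Conditions: H2 (1 atm), RhCl(PPh3)3 (10 mol%), benzene–EtOH (1:1), rt
Reagents that add atoms: none
Why: Homogeneous hydrogenation with RhCl(PPh3)3 should saturate the unhindered 1,1-disubstituted alkene and leave the chelated aryl aldehydes, the phenols and the tertiary alcohols untouched; no stereocentre is formed.

## Compound list

1 | (R)-α-terpineol | CC1=CC[C@H](C(C)(C)O)CC1 | starting material
2 | (R)-α-terpineol triethylsilyl ether | CC1=CC[C@H](C(C)(C)O[Si](CC)(CC)CC)CC1 | intermediate
3 | secondary ozonide of 2 (1,2,4-trioxolane across the former C=C carbons, mixture at the trioxolane carbons; not isolated) | CC12OOC(O1)C[C@H](C(C)(C)O[Si](CC)(CC)CC)CC2 | intermediate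
4 | (3R)-6-oxo-3-[2-(triethylsilyloxy)propan-2-yl]heptanal | CC(=O)CC[C@@H](C(C)(C)O[Si](CC)(CC)CC)CC=O | intermediate
5 | 2-(triphenylphosphoranylidene)propanal | CC(C=O)=P(c1ccccc1)(c1ccccc1)c1ccccc1 | starting material
6 | (2E,5R)-2-methyl-8-oxo-5-[2-(triethylsilyloxy)propan-2-yl]non-2-enal | CC(=O)CC[C@@H](C(C)(C)O[Si](CC)(CC)CC)C/C=C(\C)C=O | intermediate
7 | methyltriphenylphosphonium bromide | C[P+](c1ccccc1)(c1ccccc1)c1ccccc1.[Br-] | starting material
8 | (5R,7E)-8-methyl-5-[2-(triethylsilyloxy)propan-2-yl]deca-7,9-dien-2-one | CC(=O)CC[C@@H](C(C)(C)O[Si](CC)(CC)CC)C/C=C(\C)C=C | intermediate
9 | triethyl phosphonoacetate | CCOC(=O)CP(=O)(OCC)OCC | starting material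
10 | ethyl (2E,6R,8E)-3,9-dimethyl-6-[2-(triethylsilyloxy)propan-2-yl]undeca-2,8,10-trienoate | CCOC(=O)/C=C(\C)CC[C@@H](C(C)(C)O[Si](CC)(CC)CC)C/C=C(\C)C=C | intermediate
11 | (2E,6R,8E)-3,9-dimethyl-6-[2-(triethylsilyloxy)propan-2-yl]undeca-2,8,10-trien-1-ol | OC/C=C(\C)CC[C@@H](C(C)(C)O[Si](CC)(CC)CC)C/C=C(\C)C=C | intermediate
12 | (2E,6R,8E)-3,9-dimethyl-6-[2-(triethylsilyloxy)propan-2-yl]undeca-2,8,10-trienal (precursor of the key step) | O=C/C=C(\C)CC[C@@H](C(C)(C)O[Si](CC)(CC)CC)C/C=C(\C)C=C | intermediate
13 | trans-fused Δ3-octalin: 4,10-dimethyl-7-[2-(triethylsilyloxy)propan-2-yl]octal-3-ene-1-carbaldehyde; formyl on C1 β (equatorial, cis to the C10 methyl), H on C5 α, branch on C7 β, methyl on C10 β | O=C[C@@H]1CC=C(C)[C@@H]2C[C@H](C(C)(C)O[Si](CC)(CC)CC)CC[C@]21C | intermediate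
14 | 3α,4α-epoxide of 13 (epoxide oxygen α, C4 methyl β) | O=C[C@@H]1C[C@H]3O[C@@]3(C)[C@@H]2C[C@H](C(C)(C)O[Si](CC)(CC)CC)CC[C@]21C | intermediate
15 | 3α,4α-epoxy decalin with 1β-hydroxymethyl group (not isolated) | OC[C@@H]1C[C@H]3O[C@@]3(C)[C@@H]2C[C@H](C(C)(C)O[Si](CC)(CC)CC)CC[C@]21C | intermediate
16 | trans-decalin diol: 1β-hydroxymethyl, 4α-hydroxy-4β-methyl, 5α-H, 7β-[2-(triethylsilyloxy)propan-2-yl], 10β-methyl | OC[C@@H]1CC[C@@](C)(O)[C@@H]2C[C@H](C(C)(C)O[Si](CC)(CC)CC)CC[C@]21C | intermediate
17 | trans-decalin hydroxy aldehyde: 1β-formyl, 4α-hydroxy-4β-methyl, 5α-H, 7β-[2-(triethylsilyloxy)propan-2-yl], 10β-methyl | O=C[C@@H]1CC[C@@](C)(O)[C@@H]2C[C@H](C(C)(C)O[Si](CC)(CC)CC)CC[C@]21C | intermediate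
18 | 2,4,6-trihydroxyisophthalaldehyde | O=Cc1c(O)cc(O)c(C=O)c1O | starting material
19 | methallyltrimethylsilane | C=C(C)C[Si](C)(C)C | starting material
20 | o-quinone methide from 17 and 18 (exocyclic C1′=Cα bond, geometry not fixed; not isolated) | O=CC1=C(O)C(C=O)=C(O)C(=C[C@@H]2CC[C@@](C)(O)[C@@H]3C[C@H](C(C)(C)O[Si](CC)(CC)CC)CC[C@]32C)C1=O | intermediate
21 | 5,7-dihydroxy-2-methyl-2-(trimethylsilylmethyl)chroman-6,8-dicarbaldehyde with the decalin of 17 on C4; chroman C4 = Cα, configured as in 23; both epimers at chroman C2 | C[Si](C)(C)CC1(C)C[C@@H]([C@@H]2CC[C@@](C)(O)[C@@H]3C[C@H](C(C)(C)O[Si](CC)(CC)CC)CC[C@]32C)c2c(O)c(C=O)c(O)c(C=O)c2O1 | intermediate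
22 | methallyl analogue of the target (2-methylprop-2-enyl in place of isobutyl on Cα; Cα S) | C=C(C)C[C@H](c1c(O)c(C=O)c(O)c(C=O)c1O)[C@@H]1CC[C@@](C)(O)[C@@H]2C[C@H](C(C)(C)O)CC[C@]21C | intermediate
23 | target | CC(C)C[C@H](c1c(O)c(C=O)c(O)c(C=O)c1O)[C@@H]1CC[C@@](C)(O)[C@@H]2C[C@H](C(C)(C)O)CC[C@]21C | target

## Step count and least certain steps

Total step count: 14. Longest linear sequence: 14 steps, from 1 to 23; 5, 7, 9, 18 and 19 enter as purchased compounds.

Step 8 (key step).
- What may go wrong: the fully substituted dienophile carbon C10 slows the cycloaddition so much that other processes overtake it. These are Lewis-acid-induced cationic oligomerisation of the 2-methyl diene, methyl transfer from aluminium to the formyl group, E/Z isomerisation of the complexed enal (which would erode the cis relation of formyl group and angular methyl) and loss of the silyl ether.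
- Fallback, from 12 back to 13: 12 would be converted with 1,2-bis(trimethylsilyloxy)ethane and catalytic TMSOTf at −78 °C into trienal dioxolane F1. More TMSOTf at −78 to −40 °C should open the dioxolane to an alkoxy-substituted allyl cation, a far stronger dienophile than the aluminium-bound enal. An ionic intramolecular Diels–Alder reaction should then close both rings to octalin dioxolane F2, and pyridinium p-toluenesulfonate in wet acetone would hydrolyse F2 to 13.

Step 12.
- What may go wrong: slow condensation of the α-branched, neopentyl-type aldehyde 17 with 18 keeps the stationary concentration of 20 low. Then 20 tautomerises to the conjugated vinylphenol with scrambling at C1 before the weakly nucleophilic alkene 19 captures it. A second concern is insufficient facial bias at Cα.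
- Fallback, from 17 back to 21: formation and capture of the quinone methide would be separated. 17, 18 and p-TolSO2Na under mild acid (HCO2H, CH2Cl2–H2O, rt) should give benzylic sulfone F3, because the sulfinate is a strong soft nucleophile that drains the condensation equilibrium. Treating F3 with K2CO3 in the presence of excess 19 (dioxane, rt to 60 °C) would release 20 cleanly by elimination of sulfinate at a temperature where the oxa-Diels–Alder reaction to 21 can follow.

Step 10.
- What may go wrong: the diequatorial opening at C3 is slow, so hydride delivery at C4 or Lewis-acid-induced rearrangement of the epoxide to a C3 carbonyl or an allylic alcohol may compete. Incomplete α-face selectivity in step 9 would add the C4 epimer.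
- Fallback, from 13 back to 16 (it also by-passes step 9): NaBH4 in MeOH at 0 °C would reduce 13 to octalin methanol F4. A Mukaiyama hydration (Co(acac)2, PhSiH3, O2, i-PrOH, rt, phosphine work-up) would then add hydrogen to C3 and oxygen to the tertiary C4 radical. Oxygen should be captured from the α face, away from the axial C10 methyl, giving 16.

Step 5.
- What may go wrong: limited E/Z selectivity in the olefination of a methyl ketone and a difficult separation of the geometric isomers, which would carry the wrong dienophile geometry into step 8.
- Fallback, from 8 back to 11: kinetic enolisation of 8 at the methyl group (LiN(i-Pr)2, THF, −78 °C) and trapping with diethyl chlorophosphate would give enol phosphate F5. Excess LiN(i-Pr)2 would eliminate it to terminal alkyne F6. Negishi carboalumination (Me3Al, Cp2ZrCl2 cat., CH2Cl2) adds methyl and aluminium syn across the alkyne to give E-alkenyldimethylalane F7. Trapping F7 in the same flask with paraformaldehyde should give 11 as a single geometric isomer, replacing steps 5 and 6.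

## Further compounds

F1 | step 8 | trienal dioxolane: 2-[(1E,5R,7E)-2,8-dimethyl-5-[2-(triethylsilyloxy)propan-2-yl]deca-1,7,9-trienyl]-1,3-dioxolane | C1(OCCO1)/C=C(\C)CC[C@@H](C(C)(C)O[Si](CC)(CC)CC)C/C=C(\C)C=C
F2 | step 8 | octalin dioxolane: ethylene acetal of 13, same configuration | C3(OCCO3)[C@@H]1CC=C(C)[C@@H]2C[C@H](C(C)(C)O[Si](CC)(CC)CC)CC[C@]21C
F3 | step 12 | benzylic sulfone: Cα carries p-tolylsulfonyl, the arene of 18 and the decalin of 17; both Cα epimers | Cc1ccc(cc1)S(=O)(=O)C(c1c(O)c(C=O)c(O)c(C=O)c1O)[C@@H]1CC[C@@](C)(O)[C@@H]2C[C@H](C(C)(C)O[Si](CC)(CC)CC)CC[C@]21C
F4 | step 10 | octalin methanol: 1β-hydroxymethyl analogue of 13 | OC[C@@H]1CC=C(C)[C@@H]2C[C@H](C(C)(C)O[Si](CC)(CC)CC)CC[C@]21C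
F5 | step 5 | enol phosphate: diethyl (5R,7E)-8-methyl-5-[2-(triethylsilyloxy)propan-2-yl]deca-1,7,9-trien-2-yl phosphate | C=C(OP(=O)(OCC)OCC)CC[C@@H](C(C)(C)O[Si](CC)(CC)CC)C/C=C(\C)C=C
F6 | step 5 | terminal alkyne: (5R,7E)-8-methyl-5-[2-(triethylsilyloxy)propan-2-yl]deca-7,9-dien-1-yne | C#CCC[C@@H](C(C)(C)O[Si](CC)(CC)CC)C/C=C(\C)C=C
F7 | step 5 | E-alkenyldimethylalane from F6 (aluminium cis to the new methyl) | C[Al](C)/C=C(\C)CC[C@@H](C(C)(C)O[Si](CC)(CC)CC)C/C=C(\C)C=C
A1 | alternative 1 | ring A ketone: cyclohexanone with C5 carbonyl, C10 methyl (configuration open), C4 methyl and trimethylsilyloxy, C1 bearing the Cα branch with isobutyl and 2,4,6-trimethoxyphenyl | CC(C)C[C@H](c1c(OC)cc(OC)cc1OC)[C@@H]1CC[C@@](C)(O[Si](C)(C)C)C(=O)C1C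
A2 | alternative 1 | methyl vinyl ketone | C=CC(C)=O
A3 | alternative 1 | octalone with C5=C6 and C7 carbonyl | CC(C)C[C@H](c1c(OC)cc(OC)cc1OC)[C@@H]1CC[C@@](C)(O[Si](C)(C)C)C2=CC(=O)CC[C@]21C
A4 | alternative 2 | unprotected decalin hydroxy aldehyde (17 without the silyl group) | O=C[C@@H]1CC[C@@](C)(O)[C@@H]2C[C@H](C(C)(C)O)CC[C@]21C
A5 | alternative 2 | methallyl analogue of the target (same structure as 22) | C=C(C)C[C@H](c1c(O)c(C=O)c(O)c(C=O)c1O)[C@@H]1CC[C@@](C)(O)[C@@H]2C[C@H](C(C)(C)O)CC[C@]21C
A6 | alternative 3 | linear triyne with two diisopropylsilylene tethers and a terminal triisopropylsilyl ynol ether | CC(C)C[C@H](C#CO[Si](C(C)C)(C(C)C)OCC#CO[Si](C(C)C)(C(C)C)OCC#CO[Si](C(C)C)(C(C)C)C(C)C)[C@@H]1CC[C@@](C)(O[Si](C)(C)C)[C@@H]2C[C@H](C(C)(C)O[Si](C)(C)C)CC[C@]21C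
A7 | alternative 3 | hexasubstituted arene with two fused dioxasiline rings | CC(C)C[C@H](c1c2O[Si](C(C)C)(C(C)C)OCc2c2O[Si](C(C)C)(C(C)C)OCc2c1O[Si](C(C)C)(C(C)C)C(C)C)[C@@H]1CC[C@@](C)(O[Si](C)(C)C)[C@@H]2C[C@H](C(C)(C)O[Si](C)(C)C)CC[C@]21C
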